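## Retrosynthetic overview

1. Rings: the thiazole is bought. The 16-membered lactone is closed first, by Yamaguchi lactonisation (O–C1 bond) of the C1–C17 seco acid. The C12–C13 epoxide is formed last, by dioxirane epoxidation of the Z-olefin.
2. Chain: C11–C12 comes from a B-alkyl Suzuki coupling of fragment A (C12–C21 Z-vinyl iodide) with the C1–C11 alkene. C6–C7 comes from a chlorotitanium syn-aldol of fragment B (C1–C6 ethyl ketone) with fragment C (C7–C11 aldehyde).
3. Fragment A: C15 is set by a BINOL/Ti(OiPr)4-catalysed Keck allylation of an achiral thiazolyl enal, followed by alkene cleavage and iodo-Wittig olefination.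
4. Fragment B: C3 is set by a ketoreductase reduction of an achiral β-keto ester, and C4 by a Fráter–Seebach anti-methylation.
5. Fragment C: C8 is set by an ene-reductase reduction of methyl 2-(hydroxymethyl)acrylate, followed by chain extension with a vinyl copper reagent.

Assumption: positions are numbered as in the epothilones (C1 = lactone carbonyl, C15 = lactone carbinol), which makes the target (3S,4S,6R,7S,8S,12R,13S,15S); the enzymes are bought as panel preparations and act as catalysts.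

Abbreviations: TBS = tert-butyldimethylsilyl, TES = triethylsilyl, TBDPS = tert-butyldiphenylsilyl, PMB = 4-methoxybenzyl.

## Fragment A (C12–C21)

Step 1
Reactants: 1 2-methyl-1,3-thiazole-4-carbaldehyde; 2 2-(triphenylphosphoranylidene)propanal
Product: 3 (2E)-2-methyl-3-(2-methyl-1,3-thiazol-4-yl)prop-2-enal
Conditions: toluene, 90 °C
Reagents that add atoms: none
Why: Wittig olefination with a stabilised ylide gives the (E)-trisubstituted enal selectively, and no stereocentre is formed.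

Step 2
Reactants: 3 (2E)-2-methyl-3-(2-methyl-1,3-thiazol-4-yl)prop-2-enal; 4 allyltributylstannane
Product: 5 (1E,3S)-2-methyl-1-(2-methyl-1,3-thiazol-4-yl)hexa-1,5-dien-3-ol
Conditions: (S)-BINOL (20 mol %), Ti(OiPr)4 (10 mol %), 4 Å MS, CH2Cl2, −20 °C, 3 d; then H2O
Reagents that add atoms: none
Why: In this Keck catalytic asymmetric allylation the chiral BINOL–titanium Lewis acid binds the aldehyde and leaves only its Si face open to the stannane, which sets C15 as S (about 95% ee) as the first stereocentre of the route.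

Step 3
Reactants: 5 (1E,3S)-2-methyl-1-(2-methyl-1,3-thiazol-4-yl)hexa-1,5-dien-3-ol
Product: 6 4-[(1E,3S)-2-methyl-3-(TESO)hexa-1,5-dien-1-yl]-2-methyl-1,3-thiazole
Conditions: Et3SiCl, imidazole, DMF, 0 °C to rt
Reagents that add atoms: chlorotriethylsilane, CC[Si](Cl)(CC)CC
Why: Imidazole-promoted O-silylation installs a TES ether that can later be removed under mild acid while secondary TBS ethers stay, and C15 is untouched.

Step 4
Reactants: 6 4-[(1E,3S)-2-methyl-3-(TESO)hexa-1,5-dien-1-yl]-2-methyl-1,3-thiazole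
Product: 7 (4S,5E)-5-methyl-6-(2-methyl-1,3-thiazol-4-yl)-4-(TESO)hex-5-ene-1,2-diol (both C2 epimers)
Conditions: OsO4 (2 mol %), NMO, THF/t-BuOH/H2O, 0 °C
Reagents that add atoms: N-methylmorpholine N-oxide, C[N+]1([O-])CCOCC1; water, O
Why: In this Upjohn dihydroxylation the monosubstituted terminal alkene reacts much faster than the hindered, thiazole-conjugated trisubstituted alkene, and the new carbinol centre is destroyed in step 5.

Step 5
Reactants: 7 (4S,5E)-5-methyl-6-(2-methyl-1,3-thiazol-4-yl)-4-(TESO)hex-5-ene-1,2-diol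
Product: 8 (3S,4E)-4-methyl-5-(2-methyl-1,3-thiazol-4-yl)-3-(TESO)pent-4-enal
Conditions: NaIO4, THF/KH2PO4–K2HPO4 buffer pH 7, 0 °C
Reagents that add atoms: none
Why: Malaprade glycol cleavage at neutral pH gives the C13 aldehyde without eliminating the β-silyloxy group or cleaving the TES ether.

Step 6
Reactants: 8 (3S,4E)-4-methyl-5-(2-methyl-1,3-thiazol-4-yl)-3-(TESO)pent-4-enal; 9 ethyltriphenylphosphonium iodide
Product: 13 4-[(1E,3S,5Z)-6-iodo-2-methyl-3-(TESO)hepta-1,5-dien-1-yl]-2-methyl-1,3-thiazole, via ethylidene ylide 10 (not isolated), via iodoethylphosphonium iodide 11 (not isolated), via iodoethylidene ylide 12 (not isolated)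
Conditions: 9, n-BuLi, THF, rt; I2, −78 °C; NaN(SiMe3)2, −20 °C; then 8, −78 to −20 °C
Reagents that add atoms: iodine, II
Why: Wittig olefination with a non-stabilised α-iodo ylide (Stork–Zhao type) is kinetically cis-selective and places iodine and the C14 chain on the same side, which gives the Z-vinyl iodide.

## Fragment B (C1–C6)

Step 7
Reactants: 14 propane-1,3-diol
Product: 15 3-[(4-methoxybenzyl)oxy]propan-1-ol
Conditions: NaH (1 equiv), PMBCl (1 equiv), Bu4NI (cat.), diol (3 equiv), THF, 0 °C to rt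
Reagents that add atoms: 4-methoxybenzyl chloride, COc1ccc(CCl)cc1
Why: Williamson etherification with the diol in excess gives the mono-PMB ether as the main product.

Step 8
Reactants: 15 3-[(4-methoxybenzyl)oxy]propan-1-ol
Product: 16 3-[(4-methoxybenzyl)oxy]propanal
Conditions: TEMPO (10 mol %), PhI(OAc)2, CH2Cl2, rt
Reagents that add atoms: none
Why: Oxoammonium-catalysed (TEMPO) oxidation stops at the aldehyde and is mild enough that the β-alkoxy aldehyde does not eliminate.

Step 9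
Reactants: 16 3-[(4-methoxybenzyl)oxy]propanal; 17 ethyl diazoacetate
Product: 18 ethyl 5-[(4-methoxybenzyl)oxy]-3-oxopentanoate
Conditions: SnCl2 (10 mol %), CH2Cl2, rt
Reagents that add atoms: none
Why: In the Roskamp homologation the diazo carbon adds to the SnCl2-activated aldehyde, and a 1,2-hydride shift with loss of N2 gives the β-keto ester under nearly neutral conditions.

Step 10
Reactants: 18 ethyl 5-[(4-methoxybenzyl)oxy]-3-oxopentanoate
Product: 19 ethyl (3S)-3-hydroxy-5-[(4-methoxybenzyl)oxy]pentanoate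
Conditions: ketoreductase (S-selective member of a commercial panel), NADP+ (cat.), i-PrOH (10 vol %), KH2PO4/K2HPO4 buffer pH 7.0, MgSO4 (2 mM), 30 °C
Reagents that add atoms: none
Why: In this biocatalytic asymmetric ketone reduction the ketoreductase (NADPH-dependent oxidoreductase, EC 1.1.1) holds the β-keto ester in one orientation and delivers hydride to one carbonyl face, which sets C3 as S (>99% ee) at neutral pH while propan-2-ol recycles the cofactor.

Step 11
Reactants: 19 ethyl (3S)-3-hydroxy-5-[(4-methoxybenzyl)oxy]pentanoate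
Product: 21 ethyl (2S,3S)-3-hydroxy-5-[(4-methoxybenzyl)oxy]-2-methylpentanoate, via dilithio alkoxide-enolate 20 (not isolated)
Conditions: LiN(iPr)2 (2.2 equiv), THF, −78 to −20 °C; MeI, DMPU, −78 to 0 °C
Reagents that add atoms: iodomethane, CI; lithium diisopropylamide, [Li]N(C(C)C)C(C)C (its lithium stays only in 20)
Why: In the Fráter–Seebach alkylation the lithium-chelated six-membered alkoxide-enolate is methylated on the face away from the C3 side chain, which sets C4 as S with the 3,4-anti relationship (dr about 95:5).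

Step 12
Reactants: 21 ethyl (2S,3S)-3-hydroxy-5-[(4-methoxybenzyl)oxy]-2-methylpentanoate
Product: 22 (2S,3S)-3-hydroxy-N-methoxy-5-[(4-methoxybenzyl)oxy]-N,2-dimethylpentanamide
Conditions: MeNHOMe·HCl, i-PrMgCl, THF, −20 to 0 °C
Reagents that add atoms: N,O-dimethylhydroxylamine hydrochloride, CNOC.Cl
Why: Weinreb amidation with the magnesium amide is run on the free alcohol, whose alkoxide suppresses deprotonation at C4, so neither epimerisation nor β-elimination takes place.

Step 13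
Reactants: 22 (2S,3S)-3-hydroxy-N-methoxy-5-[(4-methoxybenzyl)oxy]-N,2-dimethylpentanamide
Product: 23 (2S,3S)-3-(TBSO)-N-methoxy-5-[(4-methoxybenzyl)oxy]-N,2-dimethylpentanamide
Conditions: TBSOTf, 2,6-lutidine, CH2Cl2, −78 to 0 °C
Reagents that add atoms: tert-butyldimethylsilyl triflate, CC(C)(C)[Si](C)(C)OS(=O)(=O)C(F)(F)F
Why: Silyl triflate O-silylation with a hindered base protects the secondary C3 alcohol without touching either stereocentre.

Step 14
Reactants: 23 (2S,3S)-3-(TBSO)-N-methoxy-5-[(4-methoxybenzyl)oxy]-N,2-dimethylpentanamide; 24 ethylmagnesium bromide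
Product: 26 (4S,5S)-5-(TBSO)-7-[(4-methoxybenzyl)oxy]-4-methylheptan-3-one, via magnesium hemiaminal chelate 25 (not isolated)
Conditions: EtMgBr, THF, 0 °C; then H2O
Reagents that add atoms: none
Why: In the Weinreb ketone synthesis the stable magnesium chelate 25 survives until work-up, so only one ethyl group adds and the α-centre C4 is never exposed to a free ketone enolate.

## Fragment C (C7–C11)

Step 15
Reactants: 27 methyl 2-(hydroxymethyl)acrylate
Product: 28 methyl (2R)-3-hydroxy-2-methylpropanoate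
Conditions: ene-reductase (Old Yellow Enzyme family), NAD+ (cat.), formate dehydrogenase, HCO2Na, Tris-HCl buffer pH 7.5, 30 °C
Reagents that add atoms: none
Why: In this biocatalytic asymmetric alkene reduction the ene-reductase (flavin-dependent oxidoreductase, EC 1.6.99.1) passes hydride from reduced flavin to the CH2 terminus and a tyrosine proton to Cα from the opposite face, which sets the future C8 centre as R here (>99% ee).

Step 16
Reactants: 28 methyl (2R)-3-hydroxy-2-methylpropanoate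
Product: 29 methyl (2R)-3-(TBDPSO)-2-methylpropanoate
Conditions: TBDPSCl, imidazole, DMF, rt
Reagents that add atoms: tert-butyl(chloro)diphenylsilane, CC(C)(C)[Si](Cl)(c1ccccc1)c1ccccc1
Why: Imidazole-promoted O-silylation masks the future C7 oxygen and makes the small intermediates non-volatile.

Step 17
Reactants: 29 methyl (2R)-3-(TBDPSO)-2-methylpropanoate
Product: 30 (2S)-3-(TBDPSO)-2-methylpropan-1-ol
Conditions: i-Bu2AlH (2.5 equiv), CH2Cl2, −78 to 0 °C
Reagents that add atoms: none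
Why: Hydride reduction of the ester to the primary alcohol leaves the centre untouched, and the descriptor changes only because the priorities change.

Step 18
Reactants: 30 (2S)-3-(TBDPSO)-2-methylpropan-1-ol
Product: 31 (2R)-tert-butyl(3-iodo-2-methylpropoxy)diphenylsilane
Conditions: I2, PPh3, imidazole, CH2Cl2, 0 °C to rt
Reagents that add atoms: iodine, II
Why: Appel-type iodination displaces the activated primary oxygen by SN2 at a carbon that is not stereogenic.

Step 19
Reactants: 31 (2R)-tert-butyl(3-iodo-2-methylpropoxy)diphenylsilane; 32 vinylmagnesium bromide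
Product: 33 (2S)-tert-butyl[(2-methylpent-4-en-1-yl)oxy]diphenylsilane
Conditions: CH2=CHMgBr (3 equiv), CuI (20 mol %), THF/DMPU, −30 °C to rt
Reagents that add atoms: none
Why: Copper-catalysed cross-coupling of a primary alkyl iodide with a vinyl Grignard reagent adds C10–C11, and the neighbouring stereocentre takes no part.

Step 20
Reactants: 33 (2S)-tert-butyl[(2-methylpent-4-en-1-yl)oxy]diphenylsilane
Product: 34 (2S)-2-methylpent-4-en-1-ol
Conditions: Bu4NF, THF, rt
Reagents that add atoms: none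
Why: Fluoride-driven desilylation frees the alcohol, and the heavy silicon by-product separates easily from the volatile product.

Step 21
Reactants: 34 (2S)-2-methylpent-4-en-1-ol
Product: 35 (2S)-2-methylpent-4-enal
Conditions: Dess–Martin periodinane, CH2Cl2, 0 °C to rt; used at once as a solution
Reagents that add atoms: none
Why: Dess–Martin oxidation is neutral and fast, so the α-methyl aldehyde is obtained without epimerisation.

## Assembly and endgame

Step 22
Reactants: 26 (4S,5S)-5-(TBSO)-7-[(4-methoxybenzyl)oxy]-4-methylheptan-3-one; 35 (2S)-2-methylpent-4-enal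
Product: 37 (3S,4S,6R,7S,8S)-3-(TBSO)-7-hydroxy-1-[(4-methoxybenzyl)oxy]-4,6,8-trimethylundec-10-en-5-one, via chlorotitanium Z-enolate 36 (not isolated)
Conditions: TiCl4 (1.1 equiv), i-Pr2NEt (1.2 equiv), CH2Cl2, −78 °C, 1 h; then 35 (1.5 equiv), −78 °C
Reagents that add atoms: titanium tetrachloride, Cl[Ti](Cl)(Cl)Cl (stays only in 36)
Why: In this chlorotitanium aldol addition, soft enolisation occurs only at the less hindered C6 methylene to give Z-enolate 36, whose chair Zimmerman–Traxler transition state gives 6,7-syn, while the C4 methyl centre directs 4,6-syn and the Z-enolate prefers the anti-Felkin face of the aldehyde (7,8-anti), so both partners are matched for 6R,7S.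

Step 23
Reactants: 37 (3S,4S,6R,7S,8S)-3-(TBSO)-7-hydroxy-1-[(4-methoxybenzyl)oxy]-4,6,8-trimethylundec-10-en-5-one
Product: 38 (3S,4S,6R,7S,8S)-3,7-bis(TBSO)-1-[(4-methoxybenzyl)oxy]-4,6,8-trimethylundec-10-en-5-one
Conditions: TBSOTf, 2,6-lutidine, CH2Cl2, −78 to 0 °C
Reagents that add atoms: tert-butyldimethylsilyl triflate, CC(C)(C)[Si](C)(C)OS(=O)(=O)C(F)(F)F
Why: Silyl triflate O-silylation caps the hindered C7 alcohol under non-basic conditions, which blocks retro-aldol cleavage in later steps.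

Step 24
Reactants: 38 (3S,4S,6R,7S,8S)-3,7-bis(TBSO)-1-[(4-methoxybenzyl)oxy]-4,6,8-trimethylundec-10-en-5-one; 13 4-[(1E,3S,5Z)-6-iodo-2-methyl-3-(TESO)hepta-1,5-dien-1-yl]-2-methyl-1,3-thiazole
Product: 40 (3S,4S,6R,7S,8S,12Z,15S,16E)-3,7-bis(TBSO)-1-[(4-methoxybenzyl)oxy]-4,6,8,12,16-pentamethyl-17-(2-methyl-1,3-thiazol-4-yl)-15-(TESO)heptadeca-12,16-dien-5-one, via B-alkyl-9-BBN borane 39 (not isolated)
Conditions: 9-BBN-H, THF, rt; then 13, PdCl2(dppf) (10 mol %), AsPh3, Cs2CO3, DMF/H2O, rt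
Reagents that add atoms: 9-borabicyclo[3.3.1]nonane, C1CC2CCCC(C1)B2 (stays only in 39)
Why: In this hydroboration and B-alkyl Suzuki–Miyaura coupling, 9-BBN-H adds anti-Markovnikov to the terminal alkene far faster than it reduces the hindered doubly branched ketone, and the coupling keeps the vinyl iodide geometry to give the 12Z alkene.

Step 25
Reactants: 40 the fully protected C1–C21 chain
Product: 41 (3S,4S,6R,7S,8S,12Z,15S,16E)-3,7-bis(TBSO)-1-hydroxy-4,6,8,12,16-pentamethyl-17-(2-methyl-1,3-thiazol-4-yl)-15-(TESO)heptadeca-12,16-dien-5-one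
Conditions: DDQ, CH2Cl2/KH2PO4–K2HPO4 buffer pH 7, 0 °C
Reagents that add atoms: none
Why: Oxidative PMB cleavage by hydride abstraction from the electron-rich benzylic position is specific for the PMB ether, and the buffer protects the TES ether.

Step 26
Reactants: 41 the C1 primary alcohol
Product: 42 (3S,4S,6R,7S,8S,12Z,15S,16E)-3,7-bis(TBSO)-4,6,8,12,16-pentamethyl-17-(2-methyl-1,3-thiazol-4-yl)-5-oxo-15-(TESO)heptadeca-12,16-dienal
Conditions: Dess–Martin periodinane, pyridine, CH2Cl2, 0 °C to rt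
Reagents that add atoms: none
Why: Pyridine-buffered Dess–Martin oxidation converts the only free alcohol to the aldehyde without acid or strong base, so C4 and C6 keep their configuration.

Step 27
Reactants: 42 the C1 aldehyde
Product: 43 (3S,4S,6R,7S,8S,12Z,15S,16E)-3,7-bis(TBSO)-4,6,8,12,16-pentamethyl-17-(2-methyl-1,3-thiazol-4-yl)-5-oxo-15-(TESO)heptadeca-12,16-dienoic acid
Conditions: NaClO2, NaH2PO4, 2-methylbut-2-ene, t-BuOH/H2O, rt
Reagents that add atoms: sodium chlorite, [Na+].[O-]Cl=O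
Why: Pinnick oxidation is selective for the aldehyde, and the alkene scavenger removes hypochlorous acid before it can attack the chain olefins or the thiazole.

Step 28
Reactants: 43 the C15-TES carboxylic acid
Product: 44 (3S,4S,6R,7S,8S,12Z,15S,16E)-3,7-bis(TBSO)-15-hydroxy-4,6,8,12,16-pentamethyl-17-(2-methyl-1,3-thiazol-4-yl)-5-oxoheptadeca-12,16-dienoic acid
Conditions: HF·pyridine, pyridine, THF, 0 °C
Reagents that add atoms: none
Why: Selective desilylation with buffered HF removes the much more labile TES ether and leaves both hindered secondary TBS ethers, without the basic fluoride that could trigger elimination at C3–C4.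

Step 29
Reactants: 44 the seco acid
Product: 46 (4S,5S,7R,8S,9S,13Z,16S)-4,8-bis(TBSO)-5,7,9,13-tetramethyl-16-[(1E)-1-(2-methyl-1,3-thiazol-4-yl)prop-1-en-2-yl]oxacyclohexadec-13-ene-2,6-dione, via mixed anhydride 45 (not isolated)
Conditions: 2,4,6-Cl3C6H2COCl, Et3N, THF, 0 °C to rt; then slow addition to DMAP, toluene (0.002 M), rt
Reagents that add atoms: 2,4,6-trichlorobenzoyl chloride, O=C(Cl)c1c(Cl)cc(Cl)cc1Cl (stays only in 45)
Why: In the Yamaguchi macrolactonisation DMAP attacks the unhindered carbonyl of mixed anhydride 45, and high dilution lets the C15 alcohol close the 16-membered ring with retention at C15.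

Step 30
Reactants: 46 the bis-TBS macrolactone
Product: 47 (4S,5S,7R,8S,9S,13Z,16S)-4,8-dihydroxy-5,7,9,13-tetramethyl-16-[(1E)-1-(2-methyl-1,3-thiazol-4-yl)prop-1-en-2-yl]oxacyclohexadec-13-ene-2,6-dione
Conditions: HF·pyridine, THF, 0 °C to rt
Reagents that add atoms: none
Why: Global fluoride desilylation in a weakly acidic medium frees both alcohols without dehydrating or epimerising the β-hydroxy ketone and without opening the lactone.

Step 31
Reactants: 47 the 12,13-olefin macrolactone diol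
Product: 48 (1S,3S,7S,8S,10R,11S,12S,16R)-7,11-dihydroxy-8,10,12,16-tetramethyl-3-[(1E)-1-(2-methyl-1,3-thiazol-4-yl)prop-1-en-2-yl]-4,17-dioxabicyclo[14.1.0]heptadecane-5,9-dione
Conditions: dimethyldioxirane (acetone solution), CH2Cl2, −50 °C
Reagents that add atoms: dimethyldioxirane, CC1(C)OO1
Why: In this concerted dioxirane epoxidation the electron-rich isolated C12–C13 alkene reacts before the thiazole-conjugated alkene, and the folded macrolactone exposes only its outer face, which sets 12R,13S with the cis geometry carried over from the Z-olefin.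

## Compound list

1 | 2-methyl-1,3-thiazole-4-carbaldehyde | Cc1nc(C=O)cs1 | starting material
2 | 2-(triphenylphosphoranylidene)propanal | CC(C=O)=P(c1ccccc1)(c1ccccc1)c1ccccc1 | starting material
3 | (2E)-2-methyl-3-(2-methyl-1,3-thiazol-4-yl)prop-2-enal | C/C(=C\c1csc(C)n1)C=O | intermediate
4 | allyltributylstannane | C=CC[Sn](CCCC)(CCCC)CCCC | starting material
5 | (1E,3S)-2-methyl-1-(2-methyl-1,3-thiazol-4-yl)hexa-1,5-dien-3-ol | C/C(=C\c1csc(C)n1)[C@@H](O)CC=C | intermediate
6 | 4-[(1E,3S)-2-methyl-3-(triethylsilyloxy)hexa-1,5-dien-1-yl]-2-methyl-1,3-thiazole | C/C(=C\c1csc(C)n1)[C@@H](O[Si](CC)(CC)CC)CC=C | intermediate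
7 | (4S,5E)-5-methyl-6-(2-methyl-1,3-thiazol-4-yl)-4-(triethylsilyloxy)hex-5-ene-1,2-diol, both C2 epimers | C/C(=C\c1csc(C)n1)[C@@H](O[Si](CC)(CC)CC)CC(O)CO | intermediate
8 | (3S,4E)-4-methyl-5-(2-methyl-1,3-thiazol-4-yl)-3-(triethylsilyloxy)pent-4-enal | C/C(=C\c1csc(C)n1)[C@@H](O[Si](CC)(CC)CC)CC=O | intermediate
9 | ethyltriphenylphosphonium iodide | CC[P+](c1ccccc1)(c1ccccc1)c1ccccc1.[I-] | starting material
10 | ethylidenetriphenylphosphorane | CC=P(c1ccccc1)(c1ccccc1)c1ccccc1 | intermediate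
11 | (1-iodoethyl)triphenylphosphonium iodide | CC(I)[P+](c1ccccc1)(c1ccccc1)c1ccccc1.[I-] | intermediate
12 | (1-iodoethylidene)triphenylphosphorane | CC(I)=P(c1ccccc1)(c1ccccc1)c1ccccc1 | intermediate
13 | 4-[(1E,3S,5Z)-6-iodo-2-methyl-3-(triethylsilyloxy)hepta-1,5-dien-1-yl]-2-methyl-1,3-thiazole | C/C(=C\c1csc(C)n1)[C@@H](O[Si](CC)(CC)CC)C/C=C(/C)I | intermediate
14 | propane-1,3-diol | OCCCO | starting material
15 | 3-[(4-methoxybenzyl)oxy]propan-1-ol | COc1ccc(COCCCO)cc1 | intermediate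
16 | 3-[(4-methoxybenzyl)oxy]propanal | COc1ccc(COCCC=O)cc1 | intermediate
17 | ethyl diazoacetate | CCOC(=O)C=[N+]=[N-] | starting material
18 | ethyl 5-[(4-methoxybenzyl)oxy]-3-oxopentanoate | CCOC(=O)CC(=O)CCOCc1ccc(OC)cc1 | intermediate
19 | ethyl (3S)-3-hydroxy-5-[(4-methoxybenzyl)oxy]pentanoate | CCOC(=O)C[C@@H](O)CCOCc1ccc(OC)cc1 | intermediate
20 | dilithio alkoxide-enolate of 19 | CCO/C(O[Li])=C/[C@@H](O[Li])CCOCc1ccc(OC)cc1 | intermediate
21 | ethyl (2S,3S)-3-hydroxy-5-[(4-methoxybenzyl)oxy]-2-methylpentanoate | CCOC(=O)[C@@H](C)[C@@H](O)CCOCc1ccc(OC)cc1 | intermediate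
22 | (2S,3S)-3-hydroxy-N-methoxy-5-[(4-methoxybenzyl)oxy]-N,2-dimethylpentanamide | CON(C)C(=O)[C@@H](C)[C@@H](O)CCOCc1ccc(OC)cc1 | intermediate
23 | (2S,3S)-3-[(tert-butyldimethylsilyl)oxy]-N-methoxy-5-[(4-methoxybenzyl)oxy]-N,2-dimethylpentanamide | CON(C)C(=O)[C@@H](C)[C@@H](O[Si](C)(C)C(C)(C)C)CCOCc1ccc(OC)cc1 | intermediate
24 | ethylmagnesium bromide | CC[Mg]Br | starting material
25 | bromomagnesium hemiaminal chelate from 23 and 24 | CCC(O[Mg]Br)(N(C)OC)[C@@H](C)[C@@H](O[Si](C)(C)C(C)(C)C)CCOCc1ccc(OC)cc1 | intermediate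
26 | (4S,5S)-5-[(tert-butyldimethylsilyl)oxy]-7-[(4-methoxybenzyl)oxy]-4-methylheptan-3-one | CCC(=O)[C@@H](C)[C@@H](O[Si](C)(C)C(C)(C)C)CCOCc1ccc(OC)cc1 | intermediate
27 | methyl 2-(hydroxymethyl)acrylate | C=C(CO)C(=O)OC | starting material
28 | methyl (2R)-3-hydroxy-2-methylpropanoate | COC(=O)[C@H](C)CO | intermediate
29 | methyl (2R)-3-[(tert-butyldiphenylsilyl)oxy]-2-methylpropanoate | COC(=O)[C@H](C)CO[Si](c1ccccc1)(c1ccccc1)C(C)(C)C | intermediate
30 | (2S)-3-[(tert-butyldiphenylsilyl)oxy]-2-methylpropan-1-ol | OC[C@H](C)CO[Si](c1ccccc1)(c1ccccc1)C(C)(C)C | intermediate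
31 | (2R)-tert-butyl(3-iodo-2-methylpropoxy)diphenylsilane | IC[C@H](C)CO[Si](c1ccccc1)(c1ccccc1)C(C)(C)C | intermediate
32 | vinylmagnesium bromide | C=C[Mg]Br | starting material
33 | (2S)-tert-butyl[(2-methylpent-4-en-1-yl)oxy]diphenylsilane | C=CC[C@H](C)CO[Si](c1ccccc1)(c1ccccc1)C(C)(C)C | intermediate
34 | (2S)-2-methylpent-4-en-1-ol | C=CC[C@H](C)CO | intermediate
35 | (2S)-2-methylpent-4-enal | C=CC[C@H](C)C=O | intermediate
36 | trichlorotitanium Z-enolate of 26 | C/C=C(\O[Ti](Cl)(Cl)Cl)[C@@H](C)[C@@H](O[Si](C)(C)C(C)(C)C)CCOCc1ccc(OC)cc1 | intermediate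
37 | (3S,4S,6R,7S,8S)-3-[(tert-butyldimethylsilyl)oxy]-7-hydroxy-1-[(4-methoxybenzyl)oxy]-4,6,8-trimethylundec-10-en-5-one | C=CC[C@H](C)[C@H](O)[C@@H](C)C(=O)[C@@H](C)[C@@H](O[Si](C)(C)C(C)(C)C)CCOCc1ccc(OC)cc1 | intermediate
38 | (3S,4S,6R,7S,8S)-3,7-bis[(tert-butyldimethylsilyl)oxy]-1-[(4-methoxybenzyl)oxy]-4,6,8-trimethylundec-10-en-5-one | C=CC[C@H](C)[C@H](O[Si](C)(C)C(C)(C)C)[C@@H](C)C(=O)[C@@H](C)[C@@H](O[Si](C)(C)C(C)(C)C)CCOCc1ccc(OC)cc1 | intermediate
39 | C11 B-alkyl-9-borabicyclo[3.3.1]nonane from 38 | C1CC2CCCC(C1)B2CCC[C@H](C)[C@H](O[Si](C)(C)C(C)(C)C)[C@@H](C)C(=O)[C@@H](C)[C@@H](O[Si](C)(C)C(C)(C)C)CCOCc1ccc(OC)cc1 | intermediate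
40 | (3S,4S,6R,7S,8S,12Z,15S,16E)-3,7-bis[(tert-butyldimethylsilyl)oxy]-1-[(4-methoxybenzyl)oxy]-4,6,8,12,16-pentamethyl-17-(2-methyl-1,3-thiazol-4-yl)-15-[(triethylsilyl)oxy]heptadeca-12,16-dien-5-one | C/C(=C\c1csc(C)n1)[C@@H](O[Si](CC)(CC)CC)C/C=C(/C)CCC[C@H](C)[C@H](O[Si](C)(C)C(C)(C)C)[C@@H](C)C(=O)[C@@H](C)[C@@H](O[Si](C)(C)C(C)(C)C)CCOCc1ccc(OC)cc1 | intermediate
41 | (3S,4S,6R,7S,8S,12Z,15S,16E)-3,7-bis[(tert-butyldimethylsilyl)oxy]-1-hydroxy-4,6,8,12,16-pentamethyl-17-(2-methyl-1,3-thiazol-4-yl)-15-[(triethylsilyl)oxy]heptadeca-12,16-dien-5-one | C/C(=C\c1csc(C)n1)[C@@H](O[Si](CC)(CC)CC)C/C=C(/C)CCC[C@H](C)[C@H](O[Si](C)(C)C(C)(C)C)[C@@H](C)C(=O)[C@@H](C)[C@@H](O[Si](C)(C)C(C)(C)C)CCO | intermediate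
42 | (3S,4S,6R,7S,8S,12Z,15S,16E)-3,7-bis[(tert-butyldimethylsilyl)oxy]-4,6,8,12,16-pentamethyl-17-(2-methyl-1,3-thiazol-4-yl)-5-oxo-15-[(triethylsilyl)oxy]heptadeca-12,16-dienal | C/C(=C\c1csc(C)n1)[C@@H](O[Si](CC)(CC)CC)C/C=C(/C)CCC[C@H](C)[C@H](O[Si](C)(C)C(C)(C)C)[C@@H](C)C(=O)[C@@H](C)[C@@H](O[Si](C)(C)C(C)(C)C)CC=O | intermediate
43 | (3S,4S,6R,7S,8S,12Z,15S,16E)-3,7-bis[(tert-butyldimethylsilyl)oxy]-4,6,8,12,16-pentamethyl-17-(2-methyl-1,3-thiazol-4-yl)-5-oxo-15-[(triethylsilyl)oxy]heptadeca-12,16-dienoic acid | C/C(=C\c1csc(C)n1)[C@@H](O[Si](CC)(CC)CC)C/C=C(/C)CCC[C@H](C)[C@H](O[Si](C)(C)C(C)(C)C)[C@@H](C)C(=O)[C@@H](C)[C@@H](O[Si](C)(C)C(C)(C)C)CC(=O)O | intermediate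
44 | (3S,4S,6R,7S,8S,12Z,15S,16E)-3,7-bis[(tert-butyldimethylsilyl)oxy]-15-hydroxy-4,6,8,12,16-pentamethyl-17-(2-methyl-1,3-thiazol-4-yl)-5-oxoheptadeca-12,16-dienoic acid | C/C(=C\c1csc(C)n1)[C@@H](O)C/C=C(/C)CCC[C@H](C)[C@H](O[Si](C)(C)C(C)(C)C)[C@@H](C)C(=O)[C@@H](C)[C@@H](O[Si](C)(C)C(C)(C)C)CC(=O)O | intermediate
45 | mixed anhydride of 44 and 2,4,6-trichlorobenzoic acid | C/C(=C\c1csc(C)n1)[C@@H](O)C/C=C(/C)CCC[C@H](C)[C@H](O[Si](C)(C)C(C)(C)C)[C@@H](C)C(=O)[C@@H](C)[C@@H](O[Si](C)(C)C(C)(C)C)CC(=O)OC(=O)c1c(Cl)cc(Cl)cc1Cl | intermediate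
46 | (4S,5S,7R,8S,9S,13Z,16S)-4,8-bis[(tert-butyldimethylsilyl)oxy]-5,7,9,13-tetramethyl-16-[(1E)-1-(2-methyl-1,3-thiazol-4-yl)prop-1-en-2-yl]oxacyclohexadec-13-ene-2,6-dione | C/C(=C\c1csc(C)n1)[C@@H]1C/C=C(/C)CCC[C@H](C)[C@H](O[Si](C)(C)C(C)(C)C)[C@@H](C)C(=O)[C@@H](C)[C@@H](O[Si](C)(C)C(C)(C)C)CC(=O)O1 | intermediate
47 | (4S,5S,7R,8S,9S,13Z,16S)-4,8-dihydroxy-5,7,9,13-tetramethyl-16-[(1E)-1-(2-methyl-1,3-thiazol-4-yl)prop-1-en-2-yl]oxacyclohexadec-13-ene-2,6-dione | C/C(=C\c1csc(C)n1)[C@@H]1C/C=C(/C)CCC[C@H](C)[C@H](O)[C@@H](C)C(=O)[C@@H](C)[C@@H](O)CC(=O)O1 | intermediate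
48 | (1S,3S,7S,8S,10R,11S,12S,16R)-7,11-dihydroxy-8,10,12,16-tetramethyl-3-[(1E)-1-(2-methyl-1,3-thiazol-4-yl)prop-1-en-2-yl]-4,17-dioxabicyclo[14.1.0]heptadecane-5,9-dione (CNP0265054.1) | C/C(=C\c1csc(C)n1)[C@@H]1C[C@@H]2O[C@]2(C)CCC[C@H](C)[C@H](O)[C@@H](C)C(=O)[C@@H](C)[C@@H](O)CC(=O)O1 | target

## Step count and weak points

Total step count: 31.
Longest linear sequence: 18 steps (steps 7–14, then steps 22–31).

**Step 6 (iodo-Wittig olefination).** The yield is usually modest, the β-silyloxy aldehyde can eliminate under the basic ylide, and some E isomer or diiodide can form. The fallback sets the geometry by cross-coupling instead of by a Wittig reaction. It sets out from aldehyde 8. Ramirez olefination (CBr4, PPh3, CH2Cl2, 0 °C) gives the 1,1-dibromoalkene 4-[(1E,3S)-6,6-dibromo-2-methyl-3-(triethylsilyloxy)hexa-1,5-dien-1-yl]-2-methyl-1,3-thiazole F1. A trans-selective Negishi monomethylation (Me2Zn, PdCl2(DPEphos), THF, 0 °C to rt) then replaces only the less hindered bromine, the one trans to the chain. This gives the Z-vinyl bromide 4-[(1E,3S,5Z)-6-bromo-2-methyl-3-(triethylsilyloxy)hepta-1,5-dien-1-yl]-2-methyl-1,3-thiazole F2. F2 takes the place of 13 in the coupling with borane 39, and the route is rejoined at 40.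

**Step 22 (chlorotitanium aldol).** The risks are incomplete regiocontrol of enolisation (C6 against C4), a weaker facial bias from the 3,4-anti ketone than expected, and loss of the volatile aldehyde. The fallback makes the C6 enolate by conjugate hydride delivery instead of deprotonation. It sets out from Weinreb amide 23. Vinylmagnesium bromide 32 (THF, 0 °C, cold acidic quench) gives the enone (4S,5S)-5-[(tert-butyldimethylsilyl)oxy]-7-[(4-methoxybenzyl)oxy]-4-methylhept-1-en-3-one F3. A hydrogen-mediated reductive aldol coupling of F3 with aldehyde 35 follows (Rh(cod)2OTf, tri(2-furyl)phosphine, Li2CO3, H2 1 atm, CH2Cl2, rt). It forms the Z-rhodium enolate only at C6, never touches the C4 hydrogen, spares the isolated alkene and the PMB ether, and passes through the same syn-selective closed transition state. The route is rejoined at 37.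

**Step 24 (hydroboration and Suzuki coupling).** Aqueous Cs2CO3 could epimerise C4 or C6 or eliminate a β-silyloxy group, and the thiazole can slow the palladium catalyst. The fallback is a base-free Negishi coupling, and it sets out from 38 through borane 39.

- Mild oxidation (NaBO3·4H2O, THF/H2O) gives the alcohol (3S,4S,6R,7S,8S)-3,7-bis[(tert-butyldimethylsilyl)oxy]-11-hydroxy-1-[(4-methoxybenzyl)oxy]-4,6,8-trimethylundecan-5-one F4.
- Appel iodination (I2, PPh3, imidazole) gives the iodide (3S,4S,6R,7S,8S)-3,7-bis[(tert-butyldimethylsilyl)oxy]-11-iodo-1-[(4-methoxybenzyl)oxy]-4,6,8-trimethylundecan-5-one F5.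
- Direct zinc insertion (Zn dust, LiCl, THF), which tolerates the ketone, gives the C11 alkylzinc iodide F6.
- Coupling of F6 with vinyl iodide 13 (Pd(PPh3)4, THF, rt) proceeds with retention of geometry, and the route is rejoined at 40.

Further compounds
F1 | step 6 | 4-[(1E,3S)-6,6-dibromo-2-methyl-3-(triethylsilyloxy)hexa-1,5-dien-1-yl]-2-methyl-1,3-thiazole | C/C(=C\c1csc(C)n1)[C@@H](O[Si](CC)(CC)CC)CC=C(Br)Br
F2 | step 6 | 4-[(1E,3S,5Z)-6-bromo-2-methyl-3-(triethylsilyloxy)hepta-1,5-dien-1-yl]-2-methyl-1,3-thiazole | C/C(=C\c1csc(C)n1)[C@@H](O[Si](CC)(CC)CC)C/C=C(/C)Br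
F3 | step 22 | (4S,5S)-5-[(tert-butyldimethylsilyl)oxy]-7-[(4-methoxybenzyl)oxy]-4-methylhept-1-en-3-one | C=CC(=O)[C@@H](C)[C@@H](O[Si](C)(C)C(C)(C)C)CCOCc1ccc(OC)cc1
F4 | step 24 | (3S,4S,6R,7S,8S)-3,7-bis[(tert-butyldimethylsilyl)oxy]-11-hydroxy-1-[(4-methoxybenzyl)oxy]-4,6,8-trimethylundecan-5-one | OCCC[C@H](C)[C@H](O[Si](C)(C)C(C)(C)C)[C@@H](C)C(=O)[C@@H](C)[C@@H](O[Si](C)(C)C(C)(C)C)CCOCc1ccc(OC)cc1
F5 | step 24 | (3S,4S,6R,7S,8S)-3,7-bis[(tert-butyldimethylsilyl)oxy]-11-iodo-1-[(4-methoxybenzyl)oxy]-4,6,8-trimethylundecan-5-one | ICCC[C@H](C)[C@H](O[Si](C)(C)C(C)(C)C)[C@@H](C)C(=O)[C@@H](C)[C@@H](O[Si](C)(C)C(C)(C)C)CCOCc1ccc(OC)cc1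
F6 | step 24 | C11 alkylzinc iodide from F5 | I[Zn]CCC[C@H](C)[C@H](O[Si](C)(C)C(C)(C)C)[C@@H](C)C(=O)[C@@H](C)[C@@H](O[Si](C)(C)C(C)(C)C)CCOCc1ccc(OC)cc1
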